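Remarks before the steps. Every ring carbon keeps the number it has in the target 19, also in the bicyclo[2.2.2] intermediates: C1 is the allyl-bearing bridgehead, C2=C3 the enol ether, C4 the acetoxy carbon, C5 the methoxy bridgehead, C6 the aryl carbon, C7 the methyl carbon and C8 the carbonyl carbon. Assumption: the C8 carbinol centre of 12 to 15 is removed again in step 10; it is drawn as the epimer expected from hydride attack on the alkene-facing side, and either epimer serves.

## Analysis of the target

Compound 19 is a bicyclo[3.2.1]oct-2-en-8-one. A cyclopentanone ring (C1, C7, C6, C5, C8) is spanned by the three-carbon bridge C2=C3(OMe)–C4(OAc), so the six-membered ring C1–C2–C3–C4–C5–C8 shares C1, C8 and C5 with the five-membered ring. Both bridgeheads are fully substituted and flank the C8 carbonyl: C1 carries the allyl group and C5 a methoxy group. The five stereocentres are (1S,4S,5S,6S,7R). The aryl group on C6 and the methyl group on C7 are trans; the aryl group points to the side of the C8 bridge, the methyl group lies under the C2=C3 bridge, and the acetate on C4 stands on the face that carries C8, anti to the C5–C6 bond.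

The sensitive sites are:
- the methyl enol ether (acid);
- the allylic acetate, which can ionise to a 2-methoxyallyl cation;
- the C4 oxygen, which is β to the C8 carbonyl, so a free alkoxide there invites retro-aldol cleavage of C4–C5;
- the benzylic C5–C6 bond next to the ketone;
- the terminal alkene, which rules out hydrogenation, hydroboration and radical chain reductions.

The difficulty lies in two different quaternary bridgeheads on either side of a ketone, five contiguous stereocentres and a dense oxygen pattern, all as one enantiomer. The route rests on one observation: C1, C2=C3, C4 and the methoxy-bearing C5 beside the C8 carbonyl are the carbons of an o-quinone monoketal, and C6 is bonded to C5 where a Diels–Alder adduct of such a dienone would have it on C4, one 1,2-shift away.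

## Retrosynthetic reasoning

**19 to 16.** The C4–O bond and the C5–C6 bond of 19 are cut together and C6 is rejoined to C4, the reverse of a 1,2-shift. Forward, loss of one methoxy group from the ketal carbon C5 of 16 leaves a cation at C5, the benzylic carbon C6 moves over from C4, and the cation that appears at C4 is allylic to C2=C3 and takes up acetate. This cut is chosen because it alone turns the bicyclo[3.2.1] skeleton into a bicyclo[2.2.2]oct-5-en-2-one, which a cycloaddition delivers in one step. Cutting C1–C7 or C1–C2 instead would leave the crowded C5 centre to enolate chemistry. The forward step has to ionise a ketal deactivated by the adjacent carbonyl without harming the enol ether, move C6 and not C3 or C1, and bring the acetate to C4 on the face syn to C8.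

**16 to 11.** No skeletal bond is cut here. The C3 methoxy group of 16 is traced back to the bromine of 14, the C8 ketone to a carbinol, and the C7 methyl group through 13 and 12 to the acyl group of 11. The bromine keeps the dienone from dimerising and marks C3 for the later methoxy group, and the C7 carbonyl is what makes the two-carbon bridge a dienophile. Forward, the acyl group has to be taken down to CH3 in the presence of a vinyl bromide, a ketal and a terminal alkene. Hydride cannot spare the C8 ketone, so it is reduced with the imide and reoxidised after the methoxylation, which also keeps the non-enolisable ketone away from hot alkoxide.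

**11 to 6 and 10.** The bonds C1–C7 and C4–C6 of 11 are cut, the retron of a Diels–Alder reaction between the cyclohexadienone 6 and the cinnamoyl imide 10. This removes one ring, two skeletal bonds and four stereocentres at once and leaves two flat precursors. The forward reaction has to join the carbonyl-adjacent diene terminus C1 to the acyl-bearing carbon, place the acyl group endo so that aryl and acyl end up where the target needs them, and give the right enantiomer.

**6 to 1 and 2.** The second C5–O bond of 6 is cut (oxidative dearomatisation of phenol 5 in an alcohol that supplies the methoxy group). The allyl C–C bond of 5 is traced through the aryl allyl ether 3 (Claisen rearrangement) to 1 and 2. The para bromine of 1 blocks the para position in both the rearrangement and the oxidation.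

**10 to 7 and 8.** The N–acyl bond is cut, giving acid 7 and the auxiliary 8. The auxiliary makes the two facial adducts of the cycloaddition diastereomers and is recovered in step 6.

## Alternatives that were turned down

**Alternative 1:** crossed enone–alkene photocycloaddition followed by cyclobutane fragmentation.
- Disconnection: C1–C7, with a temporary C2–C6 bond added. An enone (C1=C2–C3=O) and the aryl-propenyl unit C6=C7, tethered through C5, are the precursors.
- Forward key step: triplet-sensitised irradiation closes the bicyclo[2.1.1]hexane of cage ketone A1 in the crossed sense that a 1,5-diene favours.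
- For it: the quaternary C1 and the C1–C7 bond form intramolecularly with no regiochemical doubt and without reagents, and no cationic end-game is needed. On these two points it is stronger than the chosen route.
- Against it: the electron-rich aryl-propenyl group takes up the triplet energy, the addition is stepwise through a 1,4-biradical, and the alkene geometry that should set C7 is lost. C6 is quaternary in A1 and becomes a CH only when C2–C6 is broken, through a planar benzylic intermediate, so its configuration is not secured. C4 is still a methylene and C8 still a ketal, so oxygenation at C4, enol ether formation and deprotection follow.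
- Comparison: the chosen route has an open question at the allyl cation, but it sets the trans C6/C7 pair by a concerted thermal reaction from the alkene geometry and carries every oxygen of the target from the start.

**Alternative 2:** asymmetric Nazarov cyclisation with hydride interception.
- Disconnection: C6–C7 of the cyclopentanone.
- Forward key step: Cu(OTf)2 with a chiral bis(oxazoline) ligand activates a cross-conjugated dienone, conrotatory closure sets the trans C6/C7 pair, and Et3SiH reduces the oxyallyl cation at C5 to give keto ester A2.
- For it: the absolute configuration comes from a catalyst. On this point it is stronger than the chosen route, which cannot count on induction from its auxiliary in a thermal reaction.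
- Against it: A2 holds only the five-membered ring. Both bridgeheads still have to be made quaternary, the ester carbon has to become C2, and C3 and C4 have to be added and closed onto an α-methoxy ketone carbon with control at C4. The regiochemistry of hydride capture between C5 and C1 is a further open point. The remainder is longer than the whole of the chosen route.
- Comparison: the chosen route forms the full carbon skeleton, both bridgeheads included, in two operations.

**Alternative 3:** intramolecular ketone α-alkenylation at the allyl bridgehead.
- Disconnection: C1–C2.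
- Forward key step: Pd2(dba)3, a bulky phosphine and KOt-Bu couple the C1 enolate of a cyclopentanone with a bromo enol ether side chain held on C5, closing the six-membered ring to silyl ether A3.
- For it: the C4 oxygen is in place with fixed position and configuration before the ring closes, so there is no partition of an allyl cation, and A3 is two steps from the target. On the C4 question it is stronger than the chosen route.
- Against it: the cyclisation substrate is a cyclopentanone with a quaternary methoxy carbon, the C6/C7 pair and a stereodefined oxygenated side chain, which is most of the synthetic problem. The alkenylpalladium intermediate can add to the allyl double bond instead of the enolate. The strong base meets a β-silyloxy ketone, and desilylation of A3 passes through the β-hydroxy ketone that is prone to retro-aldol cleavage.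
- Comparison: the chosen route reaches its cyclisation precursors in four steps from commercial materials and places its risk in one early, convergent step.

Key step: step 5

## Steps

Step 1
Reactants: 1 4-bromo-2-methoxyphenol; 2 allyl bromide
Product: 3 1-(allyloxy)-4-bromo-2-methoxybenzene
Conditions: K2CO3, acetone, reflux
Reagents that add atoms: none
Why: Williamson O-alkylation of the phenoxide with a reactive allylic halide; no competing site.

Step 2
Reactants: 3 1-(allyloxy)-4-bromo-2-methoxybenzene
Product: 5 2-allyl-4-bromo-6-methoxyphenol, via Claisen dienone 4 (not isolated)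
Conditions: N,N-diethylaniline, 190 °C
Reagents that add atoms: none
Why: Aromatic Claisen rearrangement; the only free ortho position takes the allyl group (the para position is blocked by bromine) and dienone 4 tautomerises to the phenol.

Step 3
Reactants: 5 2-allyl-4-bromo-6-methoxyphenol
Product: 6 2-allyl-4-bromo-6,6-dimethoxycyclohexa-2,4-dien-1-one
Conditions: PhI(OAc)2, MeOH, 0 °C; concentrated cold and used crude
Reagents that add atoms: methanol, CO
Why: Oxidative dearomatisation of a 2-methoxyphenol by a trivalent iodine reagent; methanol adds at the methoxy-bearing carbon to give the o-quinone monoketal, and the bromine at C3 and the allyl group at C1 slow its Diels–Alder dimerisation so that it can be handled.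

Step 4
Reactants: 7 (E)-3,4-dimethoxycinnamic acid; 8 (S)-4-benzyloxazolidin-2-one
Product: 10 (S)-4-benzyl-3-[(E)-3-(3,4-dimethoxyphenyl)acryloyl]oxazolidin-2-one, via mixed pivalic anhydride 9 (not isolated)
Conditions: t-BuCOCl, Et3N, THF, −20 °C; then LiCl, 8, −20 °C to rt
Reagents that add atoms: none
Why: One-pot N-acylation through the mixed anhydride, which is attacked at the less hindered cinnamoyl carbonyl by the LiCl-activated oxazolidinone; the E geometry is untouched.

Step 5
Reactants: 6 2-allyl-4-bromo-6,6-dimethoxycyclohexa-2,4-dien-1-one; 10 (S)-4-benzyl-3-[(E)-3-(3,4-dimethoxyphenyl)acryloyl]oxazolidin-2-one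
Product: 11 (S)-4-benzyl-3-[1-allyl-3-bromo-6-(3,4-dimethoxyphenyl)-5,5-dimethoxy-8-oxobicyclo[2.2.2]oct-2-ene-7-carbonyl]oxazolidin-2-one (acyl group on C7 syn to the C2=C3 bridge, aryl group on C6 syn to the C5–C8 bridge, C6/C7 trans)
Conditions: 6 (2 equiv, in portions), toluene, BHT (cat.), 110 °C, sealed tube; chromatography, then crystallisation
Reagents that add atoms: none
Why: Thermal, concerted, suprafacial [4+2] cycloaddition of the diene C1=C2–C3=C4 of 6 to the C6=C7 bond of 10, the closest known reaction type being the Diels–Alder reaction of masked o-benzoquinones with acrylate-type dienophiles. C1–C7 and C4–C6 form in the same step and close one six-membered ring (C1–C2–C3–C4–C6–C7) by cycloaddition, which completes the bicyclo[2.2.2]octenone. The carbonyl-adjacent terminus C1 should bond to the acyl-bearing carbon, the orientation that acrylates show with these dienones, so C7 carries the imide and C6 the aryl group. The bridgeheads C1 and C4 are fixed relative to each other by the ring, and the trans relation of C6 and C7 is carried over from the E double bond of 10. Their relation to the bridges comes from the endo transition state, in which the imide carbonyl lies under the diene, putting the acyl group syn to C2=C3 and the aryl group on the ketal side. The absolute sense is that of bonding C1 to the si face of the acyl-bearing carbon. A chelating Lewis acid is left out because the ketal is not expected to tolerate it, so the benzyl group can give only a modest bias; what the auxiliary secures is that the two facial endo adducts are diastereomers, from which 11 is separated. The step therefore needs regio-, endo and facial selectivity: the dienone carbonyl and the imide carbonyl provide the first two, the auxiliary makes the third a matter of separation, and the bromine and allyl substituents keep 6 alive long enough for the slow β-aryl dienophile.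

Step 6
Reactants: 11 Diels–Alder adduct
Product: 12 [1-allyl-3-bromo-6-(3,4-dimethoxyphenyl)-8-hydroxy-5,5-dimethoxybicyclo[2.2.2]oct-2-en-7-yl]methanol (C8 hydroxyl syn to the C6–C7 bridge)
Conditions: LiBH4, MeOH (2 equiv), THF, 0 °C to rt
Reagents that add atoms: none
Why: Reductive cleavage of the N-acyloxazolidinone to the primary alcohol with release of 8; the C8 ketone is reduced as well, hydride coming from the alkene-facing side away from the C6 aryl group, and this carbinol centre is removed in step 10. Vinyl bromide, ketal and allyl group are inert, and C7 is not epimerised.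

Step 7
Reactants: 12 diol
Product: 13 [1-allyl-3-bromo-6-(3,4-dimethoxyphenyl)-8-hydroxy-5,5-dimethoxybicyclo[2.2.2]oct-2-en-7-yl]methyl 4-methylbenzenesulfonate
Conditions: TsCl (1.2 equiv), pyridine, CH2Cl2, 0 °C
Reagents that add atoms: p-toluenesulfonyl chloride, Cc1ccc(cc1)S(Cl)(=O)=O
Why: Selective sulfonylation of the primary hydroxyl; the C8 hydroxyl sits between the quaternary C1 and the ketal carbon C5 and should not react.

Step 8
Reactants: 13 primary tosylate
Product: 14 1-allyl-3-bromo-6-(3,4-dimethoxyphenyl)-5,5-dimethoxy-7-methylbicyclo[2.2.2]oct-2-en-8-ol
Conditions: LiEt3BH (4 equiv), THF, 0 to 50 °C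
Reagents that add atoms: none
Why: SN2 displacement of the primary tosylate by hydride turns CH2OTs into the C7 methyl group; a hydride reagent is used because a radical reduction would let the primary radical add to the allyl double bond. The C8 alkoxide cannot reach the tosylate carbon, and the vinyl bromide and ketal do not react.

Step 9
Reactants: 14 vinyl bromide
Product: 15 1-allyl-6-(3,4-dimethoxyphenyl)-3,5,5-trimethoxy-7-methylbicyclo[2.2.2]oct-2-en-8-ol
Conditions: CuI (20 mol %), NaOMe (6 equiv), MeOH–NMP, 110 °C, sealed tube
Reagents that add atoms: sodium methoxide, [Na+].[O-]C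
Why: Ullmann-type copper-catalysed methoxylation of an unactivated vinyl bromide, with the double bond staying in place. C8 is present as its alkoxide and not as a ketone, which keeps that carbon out of reach of methoxide; neither elimination nor allyl isomerisation is open to this substrate.

Step 10
Reactants: 15 enol ether alcohol
Product: 16 1-allyl-6-(3,4-dimethoxyphenyl)-3,5,5-trimethoxy-7-methylbicyclo[2.2.2]oct-2-en-8-one
Conditions: Dess–Martin periodinane, NaHCO3, CH2Cl2, 0 °C to rt
Reagents that add atoms: none
Why: Dess–Martin oxidation of the hindered secondary carbinol restores the C8 ketone; the buffer keeps the released acetic acid from the enol ether.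

Step 11
Reactants: 16 enol ether ketone
Product: 19 (1S,4S,5S,6S,7R)-1-allyl-6-(3,4-dimethoxyphenyl)-3,5-dimethoxy-7-methyl-8-oxobicyclo[3.2.1]oct-2-en-4-yl acetate, via oxocarbenium ion 17 (not isolated), via allyl cation 18 (not isolated)
Conditions: Me3SiOTf (0.3 equiv), Me3SiOAc (10 equiv), 2,6-di-tert-butyl-4-methylpyridine (0.5 equiv), CH2Cl2 (0.01 M), −40 to 0 °C; Et3N quench
Reagents that add atoms: trimethylsilyl acetate, CC(=O)O[Si](C)(C)C
Why: Lewis-acid acetolysis with a Wagner–Meerwein shift: the silyl triflate removes one C5 methoxy group as Me3SiOMe, the benzylic carbon C6 migrates with retention from C4 to the cationic C5 of 17 (which turns the bicyclo[2.2.2]octenyl into the bicyclo[3.2.1]octenyl skeleton and fixes C5), and the 2-methoxyallyl cation 18 is captured at C4 by the silyl acetate. Capture should occur on the face syn to C8 and anti to the C6–C7 bridge, the side opposite the departing C6, which sets C4; the aprotic medium and the hindered base keep the enol ether from protonation.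

## Compound list

1 | 4-bromo-2-methoxyphenol | COc1cc(Br)ccc1O | starting material
2 | allyl bromide | C=CCBr | starting material
3 | 1-(allyloxy)-4-bromo-2-methoxybenzene | C=CCOc1ccc(Br)cc1OC | intermediate
4 | 6-allyl-4-bromo-2-methoxycyclohexa-2,4-dien-1-one (Claisen dienone, racemic transient) | C=CCC1C=C(Br)C=C(OC)C1=O | intermediate
5 | 2-allyl-4-bromo-6-methoxyphenol | C=CCc1cc(Br)cc(OC)c1O | intermediate
6 | 2-allyl-4-bromo-6,6-dimethoxycyclohexa-2,4-dien-1-one | C=CCC1=CC(Br)=CC(OC)(OC)C1=O | intermediate
7 | (E)-3,4-dimethoxycinnamic acid | COc1ccc(/C=C/C(=O)O)cc1OC | starting material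
8 | (S)-4-benzyloxazolidin-2-one | O=C1N[C@@H](Cc2ccccc2)CO1 | starting material
9 | (E)-3-(3,4-dimethoxyphenyl)acrylic pivalic anhydride | COc1ccc(/C=C/C(=O)OC(=O)C(C)(C)C)cc1OC | intermediate
10 | (S)-4-benzyl-3-[(E)-3-(3,4-dimethoxyphenyl)acryloyl]oxazolidin-2-one | O=C(/C=C/c1ccc(OC)c(OC)c1)N1[C@@H](Cc2ccccc2)COC1=O | intermediate
11 | Diels–Alder adduct, bicyclo[2.2.2]octenone imide (acyl syn to C2=C3, aryl syn to the C5–C8 bridge) | C=CC[C@]12C=C(Br)[C@H](C(OC)(OC)C1=O)[C@H](c1ccc(OC)c(OC)c1)[C@H]2C(=O)N1[C@@H](Cc2ccccc2)COC1=O | intermediate
12 | diol, C7 hydroxymethyl and C8 hydroxyl (hydroxyl syn to the C6–C7 bridge) | C=CC[C@]12C=C(Br)[C@H](C(OC)(OC)[C@H]1O)[C@H](c1ccc(OC)c(OC)c1)[C@H]2CO | intermediate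
13 | primary tosylate of 12 | C=CC[C@]12C=C(Br)[C@H](C(OC)(OC)[C@H]1O)[C@H](c1ccc(OC)c(OC)c1)[C@H]2COS(=O)(=O)c1ccc(C)cc1 | intermediate
14 | 1-allyl-3-bromo-6-(3,4-dimethoxyphenyl)-5,5-dimethoxy-7-methylbicyclo[2.2.2]oct-2-en-8-ol | C=CC[C@]12C=C(Br)[C@H](C(OC)(OC)[C@H]1O)[C@H](c1ccc(OC)c(OC)c1)[C@H]2C | intermediate
15 | 1-allyl-6-(3,4-dimethoxyphenyl)-3,5,5-trimethoxy-7-methylbicyclo[2.2.2]oct-2-en-8-ol | C=CC[C@]12C=C(OC)[C@H](C(OC)(OC)[C@H]1O)[C@H](c1ccc(OC)c(OC)c1)[C@H]2C | intermediate
16 | 1-allyl-6-(3,4-dimethoxyphenyl)-3,5,5-trimethoxy-7-methylbicyclo[2.2.2]oct-2-en-8-one | C=CC[C@]12C=C(OC)[C@H](C(OC)(OC)C1=O)[C@H](c1ccc(OC)c(OC)c1)[C@H]2C | intermediate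
17 | C5 oxocarbenium ion of 16 (triflate ion pair) | C=CC[C@]12C=C(OC)[C@H](C(=[O+]C)C1=O)[C@H](c1ccc(OC)c(OC)c1)[C@H]2C | intermediate
18 | bicyclo[3.2.1] 2-methoxyallyl cation C2–C3–C4 (triflate ion pair) | C=CC[C@]12C=C(OC)[CH+][C@](OC)(C1=O)[C@H](c1ccc(OC)c(OC)c1)[C@H]2C | intermediate
19 | (1S,4S,5S,6S,7R)-1-allyl-6-(3,4-dimethoxyphenyl)-3,5-dimethoxy-7-methyl-8-oxobicyclo[3.2.1]oct-2-en-4-yl acetate | C=CC[C@]12C=C(OC)[C@H](OC(C)=O)[C@](OC)(C1=O)[C@H](c1ccc(OC)c(OC)c1)[C@H]2C | target

## Step count and least certain steps

Total step count: 11. Longest linear sequence: 10 steps (steps 1, 2, 3 and 5 to 11, from 1).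

**Step 5 (key step).**
- What may go wrong: the β-aryl imide adds slowly, so dimerisation and decay of the dienone take over. The aryl group may also compete with the imide for the endo position, and the facial discrimination without chelation may be poor or favour the other face.
- Design note: (S)-8 is the enantiomer whose metal-chelated s-cis form would expose the required si face, should a mild chelating Lewis acid turn out to be tolerated.
- Fallback: it sets out from 6 and comes back at 12. Dienone 6 is heated with commercial (E)-3,4-dimethoxycinnamaldehyde, a smaller and more reactive dienophile, to give the racemic endo aldehyde adduct F1. NaBH4 reduces aldehyde and ketone to the racemic diol F2. The primary hydroxyl is esterified with (S)-naproxen (DCC, DMAP), the diastereomeric esters are separated, and the naproxen ester of the wanted enantiomer F3 is cleaved with K2CO3 in MeOH to give 12.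

**Step 11.**
- What may go wrong: the α-keto ketal may need a stronger acid than the enol ether tolerates, so the enol ether is lost through attack on the oxocarbenium ion of another molecule or through hydrolysis on work-up. The allyl cation 18 can also be captured at C2 instead of C4; its two termini differ only in the bridgehead next to them, the two allylic acetates interconvert through 18, and their ratio cannot be predicted with confidence. The veratryl ring may attack the C5 cation in competition with the shift.
- Fallback: the shift is moved to the vinyl bromide stage, where nothing is acid-labile. It sets out from 14 and comes back at 19.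
  - Dess–Martin oxidation of 14 gives the bromo ketone F4.
  - BF3·OEt2 in acetic acid brings about the same shift with acetate capture and gives the rearranged bromo allylic acetate F5.
  - Hot methoxide would turn the acetate into a C4 alkoxide that can undergo retro-aldol cleavage, so the acetate is exchanged first: HCl in MeOH gives the bromo alcohol F6, and TBSOTf with 2,6-lutidine gives the silyl ether F7.
  - CuI with NaOMe then gives the enol ether silyl ether F8, which is the same compound as A3.
  - Bu4NF buffered with AcOH gives the C4 alcohol F9, and Ac2O, pyridine and DMAP give 19.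

**Step 9.**
- What may go wrong: substitution at a vinyl bromide flanked by a bridgehead is slow, and at the temperature needed protodebromination or decay may win.
- Fallback: it sets out from 14 and comes back at 15. Miyaura borylation (PdCl2(dppf), bis(pinacolato)diboron, KOAc, dioxane, 80 °C) gives the alkenyl boronate F10. Oxidative coupling with methanol promoted by Cu(OAc)2 (Et3N, MeOH, air, rt), a Chan–Lam-type etherification, gives 15.

**Step 6.**
- What may go wrong: the exocyclic carbonyl on C7 is shielded by the quaternary C1 and the aryl-bearing C6, so hydride may open the oxazolidinone ring instead.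
- Fallback: it sets out from 11 and comes back at 12. LiOH with H2O2 in THF–water, which prefers the exocyclic carbonyl also in hindered imides, gives the carboxylic acid F11 and the auxiliary 8. LiAlH4 in THF at 0 °C reduces the acid and the ketone to 12.

## Further compounds

F1 | step 5 | racemic 1-allyl-3-bromo-6-(3,4-dimethoxyphenyl)-5,5-dimethoxy-8-oxobicyclo[2.2.2]oct-2-ene-7-carbaldehyde (enantiomer leading to 19 drawn) | C=CC[C@]12C=C(Br)[C@H](C(OC)(OC)C1=O)[C@H](c1ccc(OC)c(OC)c1)[C@H]2C=O
F2 | step 5 | racemic diol, the racemate of 12 (enantiomer leading to 19 drawn) | C=CC[C@]12C=C(Br)[C@H](C(OC)(OC)[C@H]1O)[C@H](c1ccc(OC)c(OC)c1)[C@H]2CO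
F3 | step 5 | (S)-2-(6-methoxynaphthalen-2-yl)propanoate of the primary hydroxyl of 12 | C=CC[C@]12C=C(Br)[C@H](C(OC)(OC)[C@H]1O)[C@H](c1ccc(OC)c(OC)c1)[C@H]2COC(=O)[C@@H](C)c1ccc2cc(OC)ccc2c1
F4 | step 11 | 1-allyl-3-bromo-6-(3,4-dimethoxyphenyl)-5,5-dimethoxy-7-methylbicyclo[2.2.2]oct-2-en-8-one | C=CC[C@]12C=C(Br)[C@H](C(OC)(OC)C1=O)[C@H](c1ccc(OC)c(OC)c1)[C@H]2C
F5 | step 11 | 1-allyl-3-bromo-6-(3,4-dimethoxyphenyl)-5-methoxy-7-methyl-8-oxobicyclo[3.2.1]oct-2-en-4-yl acetate | C=CC[C@]12C=C(Br)[C@H](OC(C)=O)[C@](OC)(C1=O)[C@H](c1ccc(OC)c(OC)c1)[C@H]2C
F6 | step 11 | 1-allyl-3-bromo-6-(3,4-dimethoxyphenyl)-4-hydroxy-5-methoxy-7-methylbicyclo[3.2.1]oct-2-en-8-one | C=CC[C@]12C=C(Br)[C@H](O)[C@](OC)(C1=O)[C@H](c1ccc(OC)c(OC)c1)[C@H]2C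
F7 | step 11 | tert-butyldimethylsilyl ether of F6 | C=CC[C@]12C=C(Br)[C@H](O[Si](C)(C)C(C)(C)C)[C@](OC)(C1=O)[C@H](c1ccc(OC)c(OC)c1)[C@H]2C
F8 | step 11 | 1-allyl-4-(tert-butyldimethylsilyloxy)-6-(3,4-dimethoxyphenyl)-3,5-dimethoxy-7-methylbicyclo[3.2.1]oct-2-en-8-one | C=CC[C@]12C=C(OC)[C@H](O[Si](C)(C)C(C)(C)C)[C@](OC)(C1=O)[C@H](c1ccc(OC)c(OC)c1)[C@H]2C
F9 | step 11 | 1-allyl-6-(3,4-dimethoxyphenyl)-4-hydroxy-3,5-dimethoxy-7-methylbicyclo[3.2.1]oct-2-en-8-one (deacetyl 19) | C=CC[C@]12C=C(OC)[C@H](O)[C@](OC)(C1=O)[C@H](c1ccc(OC)c(OC)c1)[C@H]2C
F10 | step 9 | 1-allyl-6-(3,4-dimethoxyphenyl)-5,5-dimethoxy-7-methyl-3-(4,4,5,5-tetramethyl-1,3,2-dioxaborolan-2-yl)bicyclo[2.2.2]oct-2-en-8-ol | C=CC[C@]12C=C(B3OC(C)(C)C(C)(C)O3)[C@H](C(OC)(OC)[C@H]1O)[C@H](c1ccc(OC)c(OC)c1)[C@H]2C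
F11 | step 6 | 1-allyl-3-bromo-6-(3,4-dimethoxyphenyl)-5,5-dimethoxy-8-oxobicyclo[2.2.2]oct-2-ene-7-carboxylic acid | C=CC[C@]12C=C(Br)[C@H](C(OC)(OC)C1=O)[C@H](c1ccc(OC)c(OC)c1)[C@H]2C(=O)O
A1 | alternative 1 | crossed photoadduct, tricyclic cage ketone with C1–C7 and C2–C6 bonds, C3 ketone and C8 dimethyl ketal | C=CC[C@]12[C@@H]3C(=O)C[C@](OC)(C1(OC)OC)[C@]3(c1ccc(OC)c(OC)c1)[C@H]2C
A2 | alternative 2 | methyl 4-(3,4-dimethoxyphenyl)-3-methoxy-5-methyl-2-oxocyclopentane-1-carboxylate | COC(=O)[C@@H]1C(=O)[C@@H](OC)[C@H](c2ccc(OC)c(OC)c2)[C@H]1C
A3 | alternative 3 | tert-butyldimethylsilyl ether of the C4 alcohol of deacetyl 19 | C=CC[C@]12C=C(OC)[C@H](O[Si](C)(C)C(C)(C)C)[C@](OC)(C1=O)[C@H](c1ccc(OC)c(OC)c1)[C@H]2C
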